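## Retrosynthetic overview

1. Numbering: ring B is C1(aryl)–C2(C9H2OH)–C3(CHO)=C4–C4a–C8a; ring A is C4a, C5, C6, C7(OH), C8(OMe), C8a. The strategy rests on the C2–C3 bond of ring B: C2 is α to the oxygenated carbon C9 and C3 is α to the formyl carbon, a 1,4-dioxygenated pair in which both carbons are natural donors. C2 is therefore made an acceptor, as the inner carbon of a C2–C9 epoxide.
2. Key disconnection, C2–C3 (ring B, the only ring built; rings A and C are bought): C3 of a ring A cinnamaldehyde, made nucleophilic by reversible addition of PMe3 at C4, opens the epoxide at C2 with inversion, and loss of PMe3 restores C3=C4.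
3. The epoxy enal comes from an epoxy benzaldehyde by Wittig formyl-olefination, and that from a 3,3-diarylpropane-1,2-diol acetal (diol to terminal epoxide, then acetal hydrolysis).
4. Disconnection C1–C8a: anti opening of the Sharpless-derived (2S,3S)-3-(3,4-dimethoxyphenyl)glycidol at its benzylic carbon by the arylmagnesium/copper reagent from ortho-lithiated benzylvanillin dimethyl acetal. This sets C1 and carries the C2 oxygen stereocentre.
5. The benzyl ether on O7 is removed in the last step, after ring B is closed.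

Key step: step 8

Remark: the hydroxy enals 15 and 16 are drawn open-chain, and a minor five-membered lactol tautomer (O9 on the formyl carbon) is taken as the same compound; locants C1–C9 follow the numbering above.

## Route

Step 1
Reactants: 1 methyl (E)-3-(3,4-dimethoxyphenyl)prop-2-enoate
Product: 2 (E)-3-(3,4-dimethoxyphenyl)prop-2-en-1-ol
Conditions: i-Bu2AlH (2.5 equiv), CH2Cl2, −78 → 0 °C; aq. KNaC4H4O6 work-up
Reagents that add atoms: none
Why: DIBAL-H reduction of an α,β-unsaturated ester proceeds by 1,2-hydride delivery only and should give the (E)-allylic alcohol with the alkene and the aryl methyl ethers untouched.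

Step 2
Reactants: 2 (E)-3-(3,4-dimethoxyphenyl)prop-2-en-1-ol
Product: 3 [(2S,3S)-3-(3,4-dimethoxyphenyl)oxiran-2-yl]methanol
Conditions: Ti(OiPr)4 (10 mol %), L-(+)-diisopropyl tartrate (12 mol %), t-BuOOH (2 equiv, in isooctane), 4 Å MS, CH2Cl2, −25 °C; cold aq. NaOH/NaCl work-up, product used promptly
Reagents that add atoms: tert-butyl hydroperoxide, CC(C)(C)OO
Why: Sharpless asymmetric epoxidation with L-(+)-tartrate delivers oxygen to the face of the (E)-allylic alcohol that gives the (2S,3S)-epoxy alcohol (the sense known for cinnamyl alcohol), which sets both epoxide carbons, while sieves, low temperature and a non-acidic work-up protect the electron-rich benzylic epoxide.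

Step 3
Reactants: 4 4-(benzyloxy)-3-methoxybenzaldehyde (benzylvanillin)
Product: 5 1-(benzyloxy)-4-(dimethoxymethyl)-2-methoxybenzene
Conditions: HC(OMe)3 (3 equiv), p-TsOH·H2O (1 mol %), MeOH, rt; Et3N quench
Reagents that add atoms: trimethyl orthoformate, COC(OC)OC; methanol, CO
Why: Acid-catalysed acetalisation driven by the orthoformate as dehydrating agent gives the dimethyl acetal, which protects the aldehyde and, together with the neighbouring methoxy group, directs the metalation of step 4.

Step 4
Reactants: 5 1-(benzyloxy)-4-(dimethoxymethyl)-2-methoxybenzene; 3 [(2S,3S)-3-(3,4-dimethoxyphenyl)oxiran-2-yl]methanol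
Product: 8 (2R,3S)-3-[3-(benzyloxy)-6-(dimethoxymethyl)-2-methoxyphenyl]-3-(3,4-dimethoxyphenyl)propane-1,2-diol, via ring A aryllithium 6 (not isolated), via ring A arylmagnesium bromide 7 (not isolated)
Conditions: 5 (2.5 equiv), n-BuLi (2.5 equiv), THF, −20 → 0 °C; MgBr2·OEt2 (2.6 equiv), −30 °C; CuI (0.25 equiv), then 3 (1 equiv), −30 → 0 °C; aq. NH4Cl/NH3 (pH 9) work-up, Et3N-treated silica
Reagents that add atoms: none
Why: Directed ortho-metalation occurs at the ring position flanked by the acetal and the methoxy group (cooperative directors), and after lithium-to-magnesium exchange the copper-catalysed opening of the 3-aryl-2,3-epoxy alcohol takes place at the benzylic carbon with inversion (anti SN2), which forms C1–C8a and sets C1 as S while the carbinol carbon C2 is carried over unchanged; one equivalent of 7 is spent on the free hydroxyl and returns 5.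

Step 5
Reactants: 8 (2R,3S)-3-[3-(benzyloxy)-6-(dimethoxymethyl)-2-methoxyphenyl]-3-(3,4-dimethoxyphenyl)propane-1,2-diol
Product: 9 (2R)-2-{(S)-[3-(benzyloxy)-6-(dimethoxymethyl)-2-methoxyphenyl](3,4-dimethoxyphenyl)methyl}oxirane
Conditions: NaH (2.5 equiv), THF, 0 °C; N-tosylimidazole (1.05 equiv), 0 °C → rt
Reagents that add atoms: none
Why: Selective sulfonylation of the primary alkoxide followed by intramolecular Williamson etherification (3-exo-tet) by the C2 alkoxide should give the terminal epoxide with retention at C2, because the C2–O bond is never broken, and the basic medium keeps the acetal and prevents its transacetalisation with the diol.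

Step 6
Reactants: 9 (2R)-2-{(S)-[3-(benzyloxy)-6-(dimethoxymethyl)-2-methoxyphenyl](3,4-dimethoxyphenyl)methyl}oxirane
Product: 10 4-(benzyloxy)-2-{(S)-(3,4-dimethoxyphenyl)[(2R)-oxiran-2-yl]methyl}-3-methoxybenzaldehyde
Conditions: pyridinium p-toluenesulfonate (10 mol %), acetone/H2O 9:1, 0 °C → rt
Reagents that add atoms: water, O
Why: Acetal hydrolysis of a para-alkoxybenzaldehyde dimethyl acetal proceeds under very mild general acid, conditions under which a non-benzylic monosubstituted epoxide, the benzyl ether and the C1 stereocentre should be stable.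

Step 7
Reactants: 10 4-(benzyloxy)-2-{(S)-(3,4-dimethoxyphenyl)[(2R)-oxiran-2-yl]methyl}-3-methoxybenzaldehyde; 11 (triphenylphosphoranylidene)acetaldehyde
Product: 12 (2E)-3-[4-(benzyloxy)-2-{(S)-(3,4-dimethoxyphenyl)[(2R)-oxiran-2-yl]methyl}-3-methoxyphenyl]prop-2-enal
Conditions: 11 (1.5 equiv), toluene, 80 °C, monitored and stopped at full conversion of 10
Reagents that add atoms: (triphenylphosphoranylidene)acetaldehyde 11, O=CC=P(c1ccccc1)(c1ccccc1)c1ccccc1
Why: Wittig olefination with the stabilised formylmethylene ylide gives the (E)-cinnamaldehyde under neutral thermal conditions that leave the epoxide intact, and a limited excess of ylide with monitoring should keep a second homologation low.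

Step 8
Reactants: 12 (2E)-3-[4-(benzyloxy)-2-{(S)-(3,4-dimethoxyphenyl)[(2R)-oxiran-2-yl]methyl}-3-methoxyphenyl]prop-2-enal
Product: 15 vitekwangin B 7-O-benzyl ether, via phosphonium enolate 13 (not isolated), via cyclised phosphonium alkoxide 14 (not isolated)
Conditions: PMe3 (0.5 equiv, 1 M in THF), t-BuOH, 0.02 M, rt → 40 °C, argon
Reagents that add atoms: none
Why: Proposed new method: PMe3 adds reversibly to C4 of the enal to give phosphonium enolate 13, whose α-carbon C3 attacks the epoxide carbon C2 anti to the C2–O bond (t-BuOH hydrogen-bonds to the epoxide oxygen and buffers the charges) to give 14, and proton transfer from C3–H to the C9 alkoxide followed by E1cB loss of PMe3 restores C3=C4 and frees the phosphine. The closest known reaction type is the trialkylphosphine-mediated intramolecular Morita–Baylis–Hillman-type alkylation of enones by tethered epoxides, alkyl halides or allylic leaving groups; an enal, and a β-aryl one, has not been shown as the pronucleophile. Ring B closes in the 6-exo-tet mode (C3 onto the inner carbon C2), the 7-endo alternative at C9 being disfavoured by ring size and trajectory. The one new stereocentre, C2, is set by SN2 inversion of the (R)-epoxide carbon, so the Sharpless-derived configuration becomes C2 (R) of 15 with the C1 aryl and C2 hydroxymethyl groups trans, while C1, which is not acidic under these conditions, is carried through. The step needs conjugate addition of the phosphine in preference to attack on the formyl group or on the epoxide, and inner-carbon regioselectivity; reversibility of the 1,2-adduct, the ortho placement of enal and epoxide arm on ring A (a six-membered transition state holding two ring A atoms) and high dilution are what should secure them.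

Step 9
Reactants: 15 vitekwangin B 7-O-benzyl ether
Product: 16 vitekwangin B
Conditions: BCl3 (3 equiv, 1 M in CH2Cl2), pentamethylbenzene (5 equiv), CH2Cl2, −78 °C; MeOH/CHCl3 quench at −78 °C, then aq. NaHCO3
Reagents that add atoms: none
Why: Lewis acid-mediated debenzylation in which the benzyl cation is trapped by pentamethylbenzene (Friedel–Crafts) is non-reductive, so the enal survives, and at −78 °C the three aryl methyl ethers should stay while the primary alcohol is only transiently borylated and released on quench.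

## Compound list

1 | methyl (E)-3-(3,4-dimethoxyphenyl)prop-2-enoate | COC(=O)/C=C/c1ccc(OC)c(OC)c1 | starting material
2 | (E)-3-(3,4-dimethoxyphenyl)prop-2-en-1-ol | OC/C=C/c1ccc(OC)c(OC)c1 | intermediate
3 | [(2S,3S)-3-(3,4-dimethoxyphenyl)oxiran-2-yl]methanol | COc1ccc([C@@H]2O[C@H]2CO)cc1OC | intermediate
4 | 4-(benzyloxy)-3-methoxybenzaldehyde | COc1cc(C=O)ccc1OCc1ccccc1 | starting material
5 | 1-(benzyloxy)-4-(dimethoxymethyl)-2-methoxybenzene | COC(OC)c1ccc(OCc2ccccc2)c(OC)c1 | intermediate
6 | [3-(benzyloxy)-6-(dimethoxymethyl)-2-methoxyphenyl]lithium | COC(OC)c1ccc(OCc2ccccc2)c(OC)c1[Li] | intermediate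
7 | [3-(benzyloxy)-6-(dimethoxymethyl)-2-methoxyphenyl]magnesium bromide | COC(OC)c1ccc(OCc2ccccc2)c(OC)c1[Mg]Br | intermediate
8 | (2R,3S)-3-[3-(benzyloxy)-6-(dimethoxymethyl)-2-methoxyphenyl]-3-(3,4-dimethoxyphenyl)propane-1,2-diol | COc1ccc([C@@H](c2c(C(OC)OC)ccc(OCc3ccccc3)c2OC)[C@@H](O)CO)cc1OC | intermediate
9 | (2R)-2-{(S)-[3-(benzyloxy)-6-(dimethoxymethyl)-2-methoxyphenyl](3,4-dimethoxyphenyl)methyl}oxirane | COc1ccc([C@@H](c2c(C(OC)OC)ccc(OCc3ccccc3)c2OC)[C@@H]4CO4)cc1OC | intermediate
10 | 4-(benzyloxy)-2-{(S)-(3,4-dimethoxyphenyl)[(2R)-oxiran-2-yl]methyl}-3-methoxybenzaldehyde | COc1ccc([C@@H](c2c(C=O)ccc(OCc3ccccc3)c2OC)[C@@H]4CO4)cc1OC | intermediate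
11 | (triphenylphosphoranylidene)acetaldehyde | O=CC=P(c1ccccc1)(c1ccccc1)c1ccccc1 | starting material
12 | (2E)-3-[4-(benzyloxy)-2-{(S)-(3,4-dimethoxyphenyl)[(2R)-oxiran-2-yl]methyl}-3-methoxyphenyl]prop-2-enal | COc1ccc([C@@H](c2c(/C=C/C=O)ccc(OCc3ccccc3)c2OC)[C@@H]4CO4)cc1OC | intermediate
13 | phosphonium enolate from addition of PMe3 to C4 of 12 (C4 configuration and enolate geometry undefined) | COc1ccc([C@@H](c2c(C(C=C[O-])[P+](C)(C)C)ccc(OCc3ccccc3)c2OC)[C@@H]4CO4)cc1OC | intermediate
14 | cyclised 4-(trimethylphosphonio) C9 alkoxide with ring B closed (C3 and C4 undefined) | COc1ccc([C@H]2c3c(ccc(OCc4ccccc4)c3OC)C([P+](C)(C)C)C(C=O)[C@@H]2C[O-])cc1OC | intermediate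
15 | vitekwangin B 7-O-benzyl ether, (3R,4S)-6-(benzyloxy)-4-(3,4-dimethoxyphenyl)-3-(hydroxymethyl)-5-methoxy-3,4-dihydronaphthalene-2-carbaldehyde | COc1ccc([C@H]2c3c(ccc(OCc4ccccc4)c3OC)C=C(C=O)[C@@H]2CO)cc1OC | intermediate
16 | vitekwangin B, (3R,4S)-4-(3,4-dimethoxyphenyl)-6-hydroxy-3-(hydroxymethyl)-5-methoxy-3,4-dihydronaphthalene-2-carbaldehyde | COc1ccc([C@H]2c3c(ccc(O)c3OC)C=C(C=O)[C@@H]2CO)cc1OC | target

## Step count and risks

Total steps: 9. Longest linear sequence: 8 (steps 1, 2, 4, 5, 6, 7, 8, 9).

**Step 8 (proposed new method).** Conjugate addition of the phosphine to the electron-rich β-aryl enal (C4 is para to the O7 ether) may be too unfavourable. Oligomerisation through the formyl group, or direct attack of PMe3 on the epoxide, would then take over.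
Fallback, from 10, returning at 15:
- Horner–Wadsworth–Emmons olefination of 10 with triethyl phosphonoacetate (NaH, THF, 0 °C) should give the ethyl (E)-enoate F1.
- PhSLi (from PhSH and n-BuLi, THF, −78 → 0 °C) adds to C4. The ester enolate opens the epoxide at C2 (Michael-initiated ring closure, 6-exo, inversion), and the C9 alkoxide closes onto the ester to give the sulfide lactone F2.
- mCPBA (1 equiv, CH2Cl2, −78 °C) gives the sulfoxide lactone F3.
- Loss of benzenesulfenic acid (toluene, 90 °C, or DBU at rt by E1cB) restores C3=C4 in the unsaturated lactone F4.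
- i-Bu2AlH (1.1 equiv, CH2Cl2, −78 °C) gives the lactol F5, which should open to the hydroxy enal 15.

**Step 4.** Transfer of the doubly ortho-substituted aryl group may be slower than magnesium-halide-promoted ionisation or rearrangement of the electron-rich benzylic epoxide, with loss of regio- and stereocontrol at C1. Metalation at the benzyl ether CH2 may also compete with ring lithiation.
Fallback, from 6, returning at 8 (it forms C1–C1′ with an unhindered nucleophile and avoids the epoxide):
- Quenching 6 with DMF gives the aldehyde F6.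
- Horner–Wadsworth–Emmons olefination with diethyl {2-oxo-2-[(4R)-2-oxo-4-phenyl-1,3-oxazolidin-3-yl]ethyl}phosphonate (LiCl, i-Pr2NEt, MeCN) gives the (E)-N-enoyl oxazolidinone F7.
- 3,4-Dimethoxyphenylmagnesium bromide with CuBr·SMe2 (THF, −40 → −10 °C) should add to the β-carbon anti to the 4-phenyl group of the chelated imide, giving the conjugate adduct F8 with C1 (S).
- NaN(SiMe3)2 (THF, −78 °C) then 2-(phenylsulfonyl)-3-phenyloxaziridine should hydroxylate the (Z)-enolate on the face away from the auxiliary phenyl, giving the α-hydroxy imide F9 with C2 (R).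
- LiBH4 (THF/MeOH, 0 °C) removes the auxiliary reductively and gives 8.

**Step 2.** Titanium- or acid-promoted opening of the electron-rich benzylic epoxide by isopropanol or tartrate, during the reaction or on work-up, would cost material and enantiomeric purity.
Fallback, from 2, returning at 3 (buffered basic dioxirane epoxidation on the protected alcohol):
- TBSCl and imidazole (DMF) give the silyl ether F10.
- Shi epoxidation with the enantiomer of the D-fructose-derived ketone (made from L-sorbose; KHSO5 as Oxone, K2CO3, Bu4NHSO4, MeCN/dimethoxymethane/aqueous buffer pH 10.5, 0 °C) should give the (2S,3S)-epoxy silyl ether F11.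
- Bu4NF (THF, 0 °C) frees 3.

## Further compounds

F1 | step 8 | ethyl (2E)-3-[4-(benzyloxy)-2-{(S)-(3,4-dimethoxyphenyl)[(2R)-oxiran-2-yl]methyl}-3-methoxyphenyl]prop-2-enoate | COc1ccc([C@@H](c2c(/C=C/C(=O)OCC)ccc(OCc3ccccc3)c2OC)[C@@H]4CO4)cc1OC
F2 | step 8 | sulfide lactone: ring B closed, 4-(phenylsulfanyl), C3 carboxyl lactonised onto O9, C1 and C2 as in 15, C3 and C4 undefined | COc1ccc([C@H]2c3c(ccc(OCc4ccccc4)c3OC)C(Sc4ccccc4)C5C(=O)OC[C@@H]52)cc1OC
F3 | step 8 | sulfoxide lactone: S-oxide of F2 | COc1ccc([C@H]2c3c(ccc(OCc4ccccc4)c3OC)C(S(=O)c4ccccc4)C5C(=O)OC[C@@H]52)cc1OC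
F4 | step 8 | unsaturated lactone: C3=C4 restored, C3 carboxyl lactonised onto O9, C1 and C2 as in 15 | COc1ccc([C@H]2c3c(ccc(OCc4ccccc4)c3OC)C=C5C(=O)OC[C@@H]52)cc1OC
F5 | step 8 | lactol: ring tautomer of 15 | COc1ccc([C@H]2c3c(ccc(OCc4ccccc4)c3OC)C=C5C(O)OC[C@@H]52)cc1OC
F6 | step 4 | 3-(benzyloxy)-6-(dimethoxymethyl)-2-methoxybenzaldehyde | COC(OC)c1ccc(OCc2ccccc2)c(OC)c1C=O
F7 | step 4 | (4R)-3-{(2E)-3-[3-(benzyloxy)-6-(dimethoxymethyl)-2-methoxyphenyl]prop-2-enoyl}-4-phenyl-1,3-oxazolidin-2-one | COC(OC)c1ccc(OCc2ccccc2)c(OC)c1/C=C/C(=O)N1[C@H](c2ccccc2)COC1=O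
F8 | step 4 | (4R)-3-{(3S)-3-[3-(benzyloxy)-6-(dimethoxymethyl)-2-methoxyphenyl]-3-(3,4-dimethoxyphenyl)propanoyl}-4-phenyl-1,3-oxazolidin-2-one | COc1ccc([C@@H](c2c(C(OC)OC)ccc(OCc3ccccc3)c2OC)CC(=O)N2[C@H](c3ccccc3)COC2=O)cc1OC
F9 | step 4 | (4R)-3-{(2R,3S)-3-[3-(benzyloxy)-6-(dimethoxymethyl)-2-methoxyphenyl]-3-(3,4-dimethoxyphenyl)-2-hydroxypropanoyl}-4-phenyl-1,3-oxazolidin-2-one | COc1ccc([C@@H](c2c(C(OC)OC)ccc(OCc3ccccc3)c2OC)[C@@H](O)C(=O)N2[C@H](c3ccccc3)COC2=O)cc1OC
F10 | step 2 | tert-butyl{[(2E)-3-(3,4-dimethoxyphenyl)prop-2-en-1-yl]oxy}dimethylsilane | COc1ccc(/C=C/CO[Si](C)(C)C(C)(C)C)cc1OC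
F11 | step 2 | tert-butyl{[(2S,3S)-3-(3,4-dimethoxyphenyl)oxiran-2-yl]methoxy}dimethylsilane | COc1ccc([C@@H]2O[C@H]2CO[Si](C)(C)C(C)(C)C)cc1OC
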